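The earlier runs and the new flask come from a simulation from invented constants.

The constants of this flask are hidden, so the charges and the earlier runs have to speak for them. The left-handed and right-handed substrates meet the coupling partner under a single-handed free catalyst, which couples them at different rates and dies in pairs, while the racemization catalyst turns one substrate into the other: a dynamic kinetic resolution.

| setting | cedar | elm | alder | flask |
|---|---|---|---|---|
| left-handed substrate | 0.30 M | 0.30 M | 0.30 M | 0.30 M |
| right-handed substrate | 0.30 M | 0.30 M | 0.30 M | 0.30 M |
| coupling partner | 0.90 M | 0.90 M | 0.90 M | 0.900 M |
| free catalyst | 1.5 mM | 1.5 mM | 2.2 mM | 1.5 mM |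
| racemization catalyst | 2 mM | 4.5 mM | 3 mM | 3.0 mM |
| impurity | 0.53 mM | 0.53 mM | 0.53 mM | 0.53 mM |
| remark | run made earlier | run made earlier | run made earlier |  |
| time |  |  |  | 4.0 min |

- cedar (time / min: left-handed product / %, right-handed product / %): 0.250: 21.5, 8.9; 0.417: 23.2, 8.0; 0.667: 23.6, 9.8; 0.833: 25.5, 10.8; 1.33: 28.0, 9.0; 2.00: 32.4, 11.6; 3.00: 32.3, 14.6
- elm (time / min: left-handed product / %, right-handed product / %): 0.250: 20.4, 8.5; 0.417: 24.5, 8.8; 0.667: 27.0, 9.8; 0.833: 27.4, 10.9; 1.33: 29.3, 11.1; 2.00: 31.5, 10.7; 3.00: 33.3, 12.0
- alder (time / min: left-handed product / %, right-handed product / %): 0.250: 20.6, 10.8; 0.833: 28.7, 11.1; 1.33: 29.6, 10.6; 2.50: 32.3, 13.0; 3.00: 31.7, 12.5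

(standard deviation of a reading: 1 percentage point)

- free catalyst is single-handed; left-handed substrate and right-handed substrate are mirror images of each other, charged as a racemate, each of them at the stated concentration
- reactions considered so far: coupling partner -> decomposition product; left-handed substrate + racemization catalyst <-> right-handed substrate + racemization catalyst; coupling partner + free catalyst + right-handed substrate -> free catalyst + right-handed product; racemization catalyst + impurity -> spent catalyst B; coupling partner + free catalyst + left-handed substrate -> free catalyst + left-handed product; 2 free catalyst -> spent catalyst A
- an excess is the difference of the two amounts in percent of their sum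
- an excess is below zero if the other one leads

- left-handed product and right-handed product together, in percent of the left-handed substrate and right-handed substrate charged together, at 4.0 min
- excess of left-handed product over right-handed product in the product at 4.0 min
- whether the exchange between left-handed substrate and right-handed substrate keeps pace with the reaction: how far the product's excess at 4.0 min gets from its value without exchange to its value with instant exchange (above 80 % keeps pace, below 20 % hardly takes part, else lags behind)

In the list of reactions each impurity takes away one racemization catalyst, so the count to make is the charge less the impurity. In the flask that leaves 2.47 mM, called the working racemization catalyst, W.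

Now read the last row of each run, at 3.00 min. Cedar has a W of 1.47 mM and a product excess of 37.7 %. Alder, which was also charged with 2.2 mM of free catalyst against 1.5 mM in cedar, has 2.47 mM and 43.4 %, and elm, with cedar's free catalyst, has 3.97 mM and 47.0 %. So, as far as readings with a scatter of 1 percentage point can show, the excess climbs with W: cedar's is lower than alder's, and alder's is lower than elm's. The totals do not follow W: 46.9 % in cedar, 44.2 % in alder, 45.3 % in elm. The flask's W matches alder's, so this reckoning reads the flask's excess from alder's row, near 43.4 %.

The forecast says 47 % for the total, above alder's reading, and 43.5 % for the excess, and it says that the exchange lags behind, “roughly halfway between the limits”.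

The flask gives 46.4 % and 45.7 %, and the exchange lags behind, at 66 % of the way. The flask's reacted part stays at 46.4 % because of the turning of free catalyst in pairs into spent catalyst A: with that step struck out, the reacted part reaches >99.9 %.

    coupling partner → decomposition product (k = 2.83 × 10⁻⁵ s⁻¹)
    left-handed substrate + racemization catalyst ⇌ right-handed substrate + racemization catalyst, rate k2*[racemization catalyst]*[left-handed substrate] forward; the back reaction follows from the equilibrium constant (k = 15.7 L mol⁻¹ s⁻¹)
    coupling partner + free catalyst + right-handed substrate → free catalyst + right-handed product (k = 53.7 L² mol⁻² s⁻¹)
    racemization catalyst + impurity → spent catalyst B (k = 7560 L mol⁻¹ s⁻¹)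
    coupling partner + free catalyst + left-handed substrate → free catalyst + left-handed product (k = 159 L² mol⁻² s⁻¹)
    2 free catalyst → spent catalyst A (k = 338 L mol⁻¹ s⁻¹)

The turning of left-handed substrate into right-handed substrate, both ways, carries part of the flask's excess: with that step struck out, the excess at 4.0 min falls from 45.7 % to 38.1 %. The racemization catalyst in the flask stands at 82.3 % of its charge, which is 2.47 mM, the W counted above. A neighbouring flask, the same but charged with 0.750 mM of racemization catalyst, has a W of 0.220 mM by the same count, and its excess is 40.8 %. In that neighbouring flask the substrates stay apart, with 25.0 % left-handed against 29.7 % right-handed.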